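The route ties the C1 carboxyl to the C10′ oxygen as an ester, which turns the open-chain target into a 14-membered benzolactone (arene C1 and C6, C1′–C10′, the ester O and C=O) holding C8′–C9′ inside the ring. Ring-closing alkyne metathesis of a diyne ester forges the C8′≡C9′ bond and the macrocycle in one operation; syn semihydrogenation of the ring alkyne can then only give the Z-alkene. The precursor is the (R)-non-2-yn-4-yl ester of 2-(dec-8-ynyl)-4,6-bis(methoxymethoxy)benzoic acid, both alkynes methyl-capped, assembled by lateral alkylation of protected methyl orsellinate and an inverting Mitsunobu esterification. Lactone opening, acetylation and MOM removal finish the synthesis.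

Key step: step 7

Remark: arene carbons are numbered from the carboxyl-bearing carbon (C1; oxygens on C2 and C4, side chain on C6) and side-chain carbons from C1′ (benzylic) to C15′; the target is 10′R, 8′Z, and 1-propynyllithium and 1,6-diiodohexane are assumed to be purchased.

Step 1
Reactants: 1 methyl orsellinate (methyl 2,4-dihydroxy-6-methylbenzoate)
Product: 2 methyl 2,4-bis(methoxymethoxy)-6-methylbenzoate
Conditions: NaH (2.4 equiv), MOMCl (2.4 equiv), DMF, 0 °C → rt
Reagents that add atoms: chloromethyl methyl ether (MOMCl), COCCl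
Why: Williamson-type O-alkylation of both phenoxides (NaH also deprotonates the hydrogen-bonded C2 phenol) should give the base-stable bis-acetal that the later anion and hydroxide steps require.

Step 2
Reactants: 3 1-propynyllithium; 4 1,6-diiodohexane
Product: 5 9-iodonon-2-yne
Conditions: 3 (1 equiv) added to 4 (3 equiv), THF/DMPU, 0 °C → rt; excess 4 recovered by distillation
Reagents that add atoms: none
Why: SN2 alkylation of a lithium acetylide by a primary iodide in a dipolar medium is reliable where an alkynylmagnesium halide would be too weak a nucleophile, and the threefold excess of the diiodide should hold back double substitution.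

Step 3
Reactants: 2 methyl 2,4-bis(methoxymethoxy)-6-methylbenzoate; 5 9-iodonon-2-yne
Product: 7 methyl 2-(dec-8-yn-1-yl)-4,6-bis(methoxymethoxy)benzoate, via lateral benzyllithium 6 (not isolated)
Conditions: LiN(i-Pr)2 (1.1 equiv), THF, −78 °C; then 5 (1.2 equiv), DMPU, −78 → −20 °C
Reagents that add atoms: none
Why: Lateral lithiation of the ortho-toluate (the ester stabilises the benzylic anion as an extended enolate) followed by SN2 alkylation builds C1′–C2′, and the iodide is chosen so that alkylation should outrun self-condensation of the anion with the ester.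

Step 4
Reactants: 7 methyl 2-(dec-8-yn-1-yl)-4,6-bis(methoxymethoxy)benzoate
Product: 8 2-(dec-8-yn-1-yl)-4,6-bis(methoxymethoxy)benzoic acid
Conditions: KOH (10 equiv), EtOH/H2O, reflux; then 1 M HCl to pH 4, 0 °C
Reagents that add atoms: potassium hydroxide, [K+].[OH-]
Why: Saponification of the hindered methyl ester needs forcing aqueous-alcoholic hydroxide, to which the MOM acetals and the internal alkyne are inert, and cold acidification only to pH 4 should spare the acetals.

Step 5
Reactants: 9 (S)-oct-1-yn-3-ol
Product: 11 (S)-non-2-yn-4-ol, via dilithium alkynolate 10 (not isolated)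
Conditions: n-BuLi (2.1 equiv), THF, −78 → −20 °C; MeI (1.1 equiv), −78 °C → rt; H2O
Reagents that add atoms: iodomethane, CI
Why: C-alkylation of the alkynol dianion should be selective because the acetylide carbon is far more nucleophilic than the aggregated lithium alkoxide in THF without a dipolar cosolvent, and the carbinol stereocentre is not touched.

Step 6
Reactants: 8 2-(dec-8-yn-1-yl)-4,6-bis(methoxymethoxy)benzoic acid; 11 (S)-non-2-yn-4-ol
Product: 12 (R)-non-2-yn-4-yl 2-(dec-8-yn-1-yl)-4,6-bis(methoxymethoxy)benzoate
Conditions: PPh3 (1.5 equiv), DIAD (1.5 equiv, added last), toluene, 0 °C → rt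
Reagents that add atoms: none
Why: In the Mitsunobu esterification the carboxylate attacks the carbinol carbon of the alkoxyphosphonium ion in an SN2 sense, which avoids the hindered acyl carbon and inverts the S alcohol to the R ester (future C10′).

Step 7
Reactants: 12 (R)-non-2-yn-4-yl 2-(dec-8-yn-1-yl)-4,6-bis(methoxymethoxy)benzoate
Product: 13 (R)-cycloalkyne benzolactone (14-membered ring; C8′≡C9′ in the ring; pentyl on C10′; MOM ethers on arene C2 and C4)
Conditions: Mo(≡CC6H4-4-OMe)(OSiPh3)3 (10 mol %), 5 Å molecular sieves, toluene (2 mM), rt → 80 °C, Ar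
Reagents that add atoms: none
Why: The molybdenum alkylidyne adds to one methyl-capped alkyne by [2+2] cycloaddition, the metallacyclobutadiene cycloreverts with loss of 2-butyne to a substrate-bound alkylidyne, and this adds to the second alkyne of the same molecule and cycloreverts again to release the cycloalkyne and the chain-carrying ethylidyne Mo≡C–CH3. The closest known reaction type is ring-closing alkyne metathesis of bis(methyl-capped) diyne esters to 12- to 18-membered arene-fused macrolactones with silanolate-ligated molybdenum alkylidynes. The single ring is closed by macrocyclisation through the new C8′≡C9′ bond, which becomes an endocyclic triple bond of the 14-membered lactone, a ring large enough to hold a linear C–C≡C–C unit. No stereocentre is formed, and C10′ keeps its R configuration because neither its C–O nor its C–H bond takes part. The step needs ring closure to win over acyclic diyne metathesis (oligomers, cyclic dimers) and needs the catalyst to leave ester and acetals alone; 2 mM dilution, trapping of 2-butyne in the sieves and the ortho placement of ester and side chain on the arene (C1 and C6) should secure the first, and the silanolate ligands the second.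

Step 8
Reactants: 13 (R)-cycloalkyne benzolactone
Product: 14 (R,Z)-cycloalkene benzolactone (14-membered ring; C8′=C9′ cis in the ring)
Conditions: H2 (1 atm), Pd/CaCO3 poisoned with Pb(OAc)2 (Lindlar catalyst), quinoline, EtOAc, rt
Reagents that add atoms: none
Why: Lindlar semihydrogenation delivers both hydrogens to one face of the ring alkyne on the poisoned palladium surface, so only the Z C8′=C9′ alkene can form, and quinoline should stop over-reduction.

Step 9
Reactants: 14 (R,Z)-cycloalkene benzolactone
Product: 15 2-[(8Z,10R)-10-hydroxypentadec-8-en-1-yl]-4,6-bis(methoxymethoxy)benzoic acid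
Conditions: KOtBu (8 equiv), H2O (2 equiv), THF, rt → 40 °C; then 1 M HCl to pH 4, 0 °C
Reagents that add atoms: water, O
Why: Poorly solvated hydroxide made from KOtBu and a little water (anhydrous-hydroxide ester cleavage, known for doubly ortho-substituted benzoates) should attack the hindered acyl carbon; acyl–oxygen cleavage leaves the C10′–O bond and its R configuration intact, and the acetals and the Z-alkene tolerate base.

Step 10
Reactants: 15 2-[(8Z,10R)-10-hydroxypentadec-8-en-1-yl]-4,6-bis(methoxymethoxy)benzoic acid
Product: 17 2-[(8Z,10R)-10-acetoxypentadec-8-en-1-yl]-4,6-bis(methoxymethoxy)benzoic acid, via mixed acetic anhydride 16 (not isolated)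
Conditions: Ac2O (5 equiv), pyridine, DMAP (cat.), CH2Cl2, 0 °C → rt; then NaHCO3, THF/H2O, rt; work-up at pH 4
Reagents that add atoms: acetic anhydride, CC(=O)OC(C)=O
Why: DMAP-catalysed acylation esterifies the secondary allylic alcohol with retention, while the carboxyl group is only transiently acetylated as a mixed anhydride that water should cleave at its unhindered acetyl carbonyl during work-up.

Step 11
Reactants: 17 2-[(8Z,10R)-10-acetoxypentadec-8-en-1-yl]-4,6-bis(methoxymethoxy)benzoic acid
Product: 18 2-[(8Z,10R)-10-acetoxypentadec-8-en-1-yl]-4,6-dihydroxybenzoic acid (target)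
Conditions: ZnBr2 (3 equiv), n-PrSH (6 equiv), CH2Cl2, 0 °C, 10–15 min; pH 4 buffer
Reagents that add atoms: none
Why: Lewis acid/thiol cleavage of methoxymethyl acetals (ZnBr2 activates the acetal, the soft thiol traps the methoxymethyl cation) is complete within minutes at 0 °C without water or protic acid, which should spare the allylic acetate and the decarboxylation-prone 2,4-dihydroxybenzoic acid.

Compound list
1 | methyl orsellinate (methyl 2,4-dihydroxy-6-methylbenzoate) | COC(=O)c1c(C)cc(O)cc1O | starting material
2 | methyl 2,4-bis(methoxymethoxy)-6-methylbenzoate | COC(=O)c1c(C)cc(OCOC)cc1OCOC | intermediate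
3 | 1-propynyllithium | [Li]C#CC | starting material
4 | 1,6-diiodohexane | ICCCCCCI | starting material
5 | 9-iodonon-2-yne | CC#CCCCCCCI | intermediate
6 | methyl 2-(lithiomethyl)-4,6-bis(methoxymethoxy)benzoate (lateral benzyllithium, formed in the flask) | COC(=O)c1c(C[Li])cc(OCOC)cc1OCOC | intermediate
7 | methyl 2-(dec-8-yn-1-yl)-4,6-bis(methoxymethoxy)benzoate | COC(=O)c1c(CCCCCCCC#CC)cc(OCOC)cc1OCOC | intermediate
8 | 2-(dec-8-yn-1-yl)-4,6-bis(methoxymethoxy)benzoic acid | OC(=O)c1c(CCCCCCCC#CC)cc(OCOC)cc1OCOC | intermediate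
9 | (S)-oct-1-yn-3-ol | CCCCC[C@@H](C#C)O | starting material
10 | dilithium salt of (S)-oct-1-yn-3-ol (C1-lithio lithium alkoxide, formed in the flask) | CCCCC[C@@H](C#C[Li])O[Li] | intermediate
11 | (S)-non-2-yn-4-ol | CCCCC[C@@H](C#CC)O | intermediate
12 | (R)-non-2-yn-4-yl 2-(dec-8-yn-1-yl)-4,6-bis(methoxymethoxy)benzoate | CCCCC[C@H](C#CC)OC(=O)c1c(OCOC)cc(OCOC)cc1CCCCCCCC#CC | intermediate
13 | (3R)-14,16-bis(methoxymethoxy)-3-pentyl-4,5-didehydro-3,6,7,8,9,10,11,12-octahydro-1H-2-benzoxacyclotetradecin-1-one (cycloalkyne benzolactone) | CCCCC[C@H]1OC(=O)c2c(OCOC)cc(OCOC)cc2CCCCCCCC#C1 | intermediate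
14 | (3R,4Z)-14,16-bis(methoxymethoxy)-3-pentyl-3,6,7,8,9,10,11,12-octahydro-1H-2-benzoxacyclotetradecin-1-one (Z-cycloalkene benzolactone) | CCCCC[C@@H]1/C=C\CCCCCCCc2cc(OCOC)cc(OCOC)c2C(=O)O1 | intermediate
15 | 2-[(8Z,10R)-10-hydroxypentadec-8-en-1-yl]-4,6-bis(methoxymethoxy)benzoic acid | CCCCC[C@H](/C=C\CCCCCCCc1cc(OCOC)cc(OCOC)c1C(=O)O)O | intermediate
16 | acetic 2-[(8Z,10R)-10-acetoxypentadec-8-en-1-yl]-4,6-bis(methoxymethoxy)benzoic anhydride (formed in the flask) | CCCCC[C@H](/C=C\CCCCCCCc1cc(OCOC)cc(OCOC)c1C(=O)OC(C)=O)OC(C)=O | intermediate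
17 | 2-[(8Z,10R)-10-acetoxypentadec-8-en-1-yl]-4,6-bis(methoxymethoxy)benzoic acid | CCCCC[C@H](/C=C\CCCCCCCc1cc(OCOC)cc(OCOC)c1C(=O)O)OC(C)=O | intermediate
18 | 2-[(8Z,10R)-10-acetoxypentadec-8-en-1-yl]-4,6-dihydroxybenzoic acid | CCCCC[C@H](/C=C\CCCCCCCc1cc(O)cc(O)c1C(=O)O)OC(C)=O | target

Total step count: 11 steps.
Longest linear sequence: 9 steps (steps 1, 3, 4, 6, 7, 8, 9, 10 and 11, from methyl orsellinate).

Steps most likely to fail

Step 7. Intermolecular diyne metathesis (oligomerisation, cyclodimerisation) may outcompete ring closure, or the catalyst may stall at the branched propargylic ester alkyne. The fallback gives up the macrocycle and makes the C7′–C8′ bond by acetylide alkylation. It sets out from 2: the lateral anion 6 is added to an excess of 1,6-diiodohexane 4 to give methyl 2-(7-iodoheptyl)-4,6-bis(methoxymethoxy)benzoate F1. Commercial (R)-oct-1-yn-3-ol (CCCCC[C@H](C#C)O) is converted with n-BuLi (2 equiv) in THF/DMPU into the dilithium salt of (R)-oct-1-yn-3-ol F2, which is alkylated at carbon by F1 to give methyl 2-[(10R)-10-hydroxypentadec-8-yn-1-yl]-4,6-bis(methoxymethoxy)benzoate F3; C10′ is then R from the start and no inversion is needed. Lindlar semihydrogenation should give methyl 2-[(8Z,10R)-10-hydroxypentadec-8-en-1-yl]-4,6-bis(methoxymethoxy)benzoate F4, and saponification of the methyl ester under the conditions of step 4 rejoins the route at 15.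

Step 9. Hydroxide may fail to attack the doubly ortho-substituted acyl carbon, and on forcing, elimination of the allylic carboxylate or migration of the alkene may take over. The fallback sets out from 14 and opens the lactone by reduction instead of hydrolysis. LiAlH4 in THF should give (8Z,10R)-1-[2-(hydroxymethyl)-3,5-bis(methoxymethoxy)phenyl]pentadec-8-en-10-ol F5. Oxidation with catalytic TEMPO and PhI(OAc)2, selective for the primary benzylic alcohol, gives 2-[(8Z,10R)-10-hydroxypentadec-8-en-1-yl]-4,6-bis(methoxymethoxy)benzaldehyde F6. Pinnick oxidation (NaClO2, NaH2PO4, 2-methyl-2-butene, t-BuOH/H2O) then rejoins the route at 15.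

Step 11. The allylic acetate may ionise or be lost, the free 2,4-dihydroxybenzoic acid may decarboxylate, or the acetal on the C4 oxygen may cleave incompletely. The fallback sets out from 15 and removes the acetals before any acetate is present. Aqueous HCl in THF at rt should give 2,4-dihydroxy-6-[(8Z,10R)-10-hydroxypentadec-8-en-1-yl]benzoic acid F7. Exhaustive acetylation (Ac2O, pyridine, DMAP) gives acetic 2,4-diacetoxy-6-[(8Z,10R)-10-acetoxypentadec-8-en-1-yl]benzoic anhydride F8, which aqueous NaHCO3 work-up hydrolyses to 2,4-diacetoxy-6-[(8Z,10R)-10-acetoxypentadec-8-en-1-yl]benzoic acid F9. NH4OAc in aqueous MeOH at rt then cleaves the two aryl acetates chemoselectively, leaving the alkyl acetate, and arrives at 18.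

Further compounds
F1 | step 7 | methyl 2-(7-iodoheptyl)-4,6-bis(methoxymethoxy)benzoate | COC(=O)c1c(CCCCCCCI)cc(OCOC)cc1OCOC
F2 | step 7 | dilithium salt of (R)-oct-1-yn-3-ol | CCCCC[C@H](C#C[Li])O[Li]
F3 | step 7 | methyl 2-[(10R)-10-hydroxypentadec-8-yn-1-yl]-4,6-bis(methoxymethoxy)benzoate | CCCCC[C@H](C#CCCCCCCCc1cc(OCOC)cc(OCOC)c1C(=O)OC)O
F4 | step 7 | methyl 2-[(8Z,10R)-10-hydroxypentadec-8-en-1-yl]-4,6-bis(methoxymethoxy)benzoate | CCCCC[C@H](/C=C\CCCCCCCc1cc(OCOC)cc(OCOC)c1C(=O)OC)O
F5 | step 9 | (8Z,10R)-1-[2-(hydroxymethyl)-3,5-bis(methoxymethoxy)phenyl]pentadec-8-en-10-ol | CCCCC[C@H](/C=C\CCCCCCCc1cc(OCOC)cc(OCOC)c1CO)O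
F6 | step 9 | 2-[(8Z,10R)-10-hydroxypentadec-8-en-1-yl]-4,6-bis(methoxymethoxy)benzaldehyde | CCCCC[C@H](/C=C\CCCCCCCc1cc(OCOC)cc(OCOC)c1C=O)O
F7 | step 11 | 2,4-dihydroxy-6-[(8Z,10R)-10-hydroxypentadec-8-en-1-yl]benzoic acid | CCCCC[C@H](/C=C\CCCCCCCc1cc(O)cc(O)c1C(=O)O)O
F8 | step 11 | acetic 2,4-diacetoxy-6-[(8Z,10R)-10-acetoxypentadec-8-en-1-yl]benzoic anhydride | CCCCC[C@H](/C=C\CCCCCCCc1cc(OC(C)=O)cc(OC(C)=O)c1C(=O)OC(C)=O)OC(C)=O
F9 | step 11 | 2,4-diacetoxy-6-[(8Z,10R)-10-acetoxypentadec-8-en-1-yl]benzoic acid | CCCCC[C@H](/C=C\CCCCCCCc1cc(OC(C)=O)cc(OC(C)=O)c1C(=O)O)OC(C)=O
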